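## Retrosynthetic overview

1. The dienoate is cut at the C3–O bond (acid 32, from (S)-2-methylbutan-1-ol). The diosphenol (C7–OH, C8=O) comes from C6=C7 of dienone 24 by dihydroxylation and dehydration, and C9=C10 from a Saegusa–Ito oxidation of enone 22.
2. Key disconnection: C1–C10. The plan rests on quaternary C5 of ring B, which carries two enone arms (C6=C7 and C9=C10 flanking C8=O). In the 4-methyl-4-alkylcyclohexa-2,5-dienone 21 it is not stereogenic and becomes so only when ring A (C1, C2, C3, C4, C5, C10) closes by 6-exo addition of a C1 radical to C10.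
3. Ring B is made first (α-methyl aldehyde 12 + methyl vinyl ketone, Robinson annulation, dehydrogenation to dienone 18); ring A is made second.
4. The C2/C3/C4 triad (2,3-syn, 3,4-anti) comes from (R)-glyceraldehyde acetonide by reagent-controlled (E)-crotylboration; C1 and C2 are the acetonide carbons.

Key step: step 12

Remark: eremophilane numbering (C1–C10) is used throughout. Compounds 10–17 are carried as mixtures at the future C5 (10 also as E/Z isomers), which is harmless because C5 is not stereogenic in dienone 18. PMB = 4-methoxybenzyl, TBS = tert-butyldimethylsilyl.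

## Route

Step 1
Reactants: 1 (E)-but-2-ene
Product: 4 diisopropyl (4S,5S)-2-[(E)-but-2-enyl]-1,3,2-dioxaborolane-4,5-dicarboxylate, via crotylpotassium 2 (not isolated), via diisopropyl crotylboronate 3 (not isolated)
Conditions: n-BuLi, KOtBu, THF, −78 → −50 °C; B(OiPr)3, −78 °C; 1 N HCl; (S,S)-diisopropyl tartrate, MgSO4, Et2O, rt
Reagents that add atoms: triisopropyl borate, CC(C)OB(OC(C)C)OC(C)C; diisopropyl (2S,3S)-tartrate, CC(C)OC(=O)[C@@H](O)[C@H](O)C(=O)OC(C)C
Why: Schlosser-base metalation gives (E)-crotylpotassium, which keeps its geometry at low temperature, and borylation followed by transesterification with the tartrate gives the chiral (E)-crotylboronate.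

Step 2
Reactants: 4 tartrate (E)-crotylboronate; 5 (R)-glyceraldehyde acetonide
Product: 7 (1R,2R)-1-[(4R)-2,2-dimethyl-1,3-dioxolan-4-yl]-2-methylbut-3-en-1-ol, via borate ester 6 (not isolated)
Conditions: 4 Å molecular sieves, toluene, −78 °C; then H2O
Reagents that add atoms: none
Why: Asymmetric crotylboration through a closed chair (Zimmerman–Traxler) transition state, in which the E geometry sets C3/C4 anti and the (S,S)-tartrate directs attack to the Re face of an aldehyde that has little facial bias of its own toward (E)-crotylboronates, setting C2/C3 syn.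

Step 3
Reactants: 7 homoallylic alcohol
Product: 8 (4R)-4-{(1R,2R)-1-[(4-methoxybenzyl)oxy]-2-methylbut-3-en-1-yl}-2,2-dimethyl-1,3-dioxolane
Conditions: NaH, PMBCl, Bu4NI (cat.), THF/DMF, 0 °C → rt
Reagents that add atoms: 4-methoxybenzyl chloride, COc1ccc(CCl)cc1
Why: Williamson etherification of the C3 alkoxide, which marks the C3 oxygen apart from the C1/C2 acetonide oxygens for the end game.

Step 4
Reactants: 8 PMB ether
Product: 9 (3S,4R)-4-[(4R)-2,2-dimethyl-1,3-dioxolan-4-yl]-4-[(4-methoxybenzyl)oxy]-3-methylbutan-2-one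
Conditions: PdCl2 (10 mol%), CuCl, O2 (1 atm), DMF/H2O (7:1), rt
Reagents that add atoms: water, O
Why: Tsuji–Wacker oxidation of the terminal alkene gives the methyl ketone (Markovnikov hydroxypalladation), turning the internal vinyl carbon into C5 and the terminal one into the C5 methyl.

Step 5
Reactants: 9 methyl ketone
Product: 10 (4R)-4-{(1R,2R)-4-methoxy-1-[(4-methoxybenzyl)oxy]-2,3-dimethylbut-3-en-1-yl}-2,2-dimethyl-1,3-dioxolane (E/Z mixture)
Conditions: MeOCH2PPh3Cl, KN(SiMe3)2, THF, 0 °C; then 9, −78 °C → rt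
Reagents that add atoms: (methoxymethyl)triphenylphosphonium chloride, COC[P+](c1ccccc1)(c1ccccc1)c1ccccc1.[Cl-]
Why: Wittig methoxymethylenation adds the one carbon that becomes C6, and low temperature is chosen so that the ylide does not enolise the ketone toward C4.

Step 6
Reactants: 10 enol ether
Product: 12 (3R,4R)-4-[(4R)-2,2-dimethyl-1,3-dioxolan-4-yl]-4-[(4-methoxybenzyl)oxy]-2,3-dimethylbutanal (both C2 epimers), via mercurio aldehyde 11 (not isolated)
Conditions: Hg(OAc)2, THF/H2O (10:1), 0 °C → rt; then aq. KI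
Reagents that add atoms: water, O
Why: Oxymercuration of the enol ether and demercuration with iodide hydrolyse it to the aldehyde under near-neutral conditions that spare the acetonide, which aqueous acid would not reliably do.

Step 7
Reactants: 12 α-methyl aldehyde; 13 methyl vinyl ketone
Product: 16 4-{(1R,2R)-1-[(4R)-2,2-dimethyl-1,3-dioxolan-4-yl]-1-[(4-methoxybenzyl)oxy]propan-2-yl}-4-methylcyclohex-2-en-1-one (both ring epimers), via keto aldehyde 14 (not isolated), via ketol 15 (not isolated)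
Conditions: MVK (slow addition), KOH (0.2 equiv), MeOH, 0 °C → rt; then aq. KOH, 60 °C
Reagents that add atoms: none
Why: Robinson annulation, in which the aldehyde with its single α-hydrogen cannot self-condense, adds through its enolate to the enone to make quaternary C5, and aldol condensation then closes ring B.

Step 8
Reactants: 16 cyclohexenone
Product: 18 4-{(1R,2R)-1-[(4R)-2,2-dimethyl-1,3-dioxolan-4-yl]-1-[(4-methoxybenzyl)oxy]propan-2-yl}-4-methylcyclohexa-2,5-dien-1-one, via silyl dienol ether 17 (not isolated)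
Conditions: LiN(iPr)2, THF, −78 °C; TMSCl; then Pd(OAc)2, MeCN, rt
Reagents that add atoms: none
Why: Saegusa–Ito oxidation of the kinetic cross-conjugated silyl dienol ether (C9 is the only enolisable position) gives the dienone without touching the PMB ether, and C5 becomes a prochiral centre.

Step 9
Reactants: 18 dienone acetonide
Product: 19 4-{(2R,3R,4R)-4,5-dihydroxy-3-[(4-methoxybenzyl)oxy]pentan-2-yl}-4-methylcyclohexa-2,5-dien-1-one
Conditions: AcOH/H2O/THF (3:1:1), 40 °C
Reagents that add atoms: none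
Why: Mild acid hydrolysis of the terminal acetonide, weak enough to avoid dienone–phenol rearrangement, PMB loss and acid-catalysed oxa-Michael addition of the C2 hydroxyl.

Step 10
Reactants: 19 diol
Product: 20 4-{(2R,3R,4S)-4-hydroxy-5-iodo-3-[(4-methoxybenzyl)oxy]pentan-2-yl}-4-methylcyclohexa-2,5-dien-1-one
Conditions: I2, PPh3, imidazole, CH2Cl2, 0 °C
Reagents that add atoms: iodine, II
Why: Appel-type (Garegg–Samuelsson) iodination is selective for the primary C1 hydroxyl of a 1,2-diol at low temperature.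

Step 11
Reactants: 20 iodohydrin
Product: 21 4-{(2R,3R,4S)-4-[(tert-butyldimethylsilyl)oxy]-5-iodo-3-[(4-methoxybenzyl)oxy]pentan-2-yl}-4-methylcyclohexa-2,5-dien-1-one
Conditions: TBSOTf, 2,6-lutidine, CH2Cl2, −78 → 0 °C
Reagents that add atoms: tert-butyldimethylsilyl triflate, CC(C)(C)[Si](C)(C)OS(=O)(=O)C(F)(F)F
Why: Silylation with the triflate and a hindered, non-nucleophilic base protects C2–OH without closing the iodohydrin to an epoxide.

Step 12
Reactants: 21 iodo dienone
Product: 22 (4aR,5R,6R,7R,8aR)-7-[(tert-butyldimethylsilyl)oxy]-6-[(4-methoxybenzyl)oxy]-4a,5-dimethyl-4a,5,6,7,8,8a-hexahydronaphthalen-2(1H)-one (cis-fused)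
Conditions: Bu3SnH, AIBN (syringe pump), PhH (5 mM), 80 °C
Reagents that add atoms: none
Why: Bu3Sn• abstracts iodine from 21 to give the primary C1 radical, which adds to the enone β-carbon C10 (a nucleophilic alkyl radical meeting an electron-poor alkene), and the C9 α-keto radical so formed is reduced by Bu3SnH; the closest known reaction type is the tin hydride cyclization of haloalkyl tethers onto 4,4-disubstituted cyclohexa-2,5-dienones. Ring A (C1, C2, C3, C4, C5, C10) closes in the 6-exo-trig mode, and because the tether hangs from C5 it can reach C10 only on its own face, so the ring fusion is cis and C10 is set by this geometric constraint (it is erased again in step 13). Attack is perpendicular to the dienone plane, so whichever arm reacts the spectator arm lies pseudo-axial and the C5 methyl pseudo-equatorial on the forming chair, and the new C5 configuration is decided only by which chair the C1–C5 tether adopts, that is by the C2, C3 and C4 stereocentres. The chair with C2-OTBS and C3-OPMB equatorial and the C4 methyl axial leads to the arm that puts the C5 methyl cis to the C4 methyl, whereas the other chair needs both oxygens axial with C3-OPMB syn-axial to the spectator arm. The step thus needs selection between two diastereotopic enone arms, which this conformational bias of the substrate should secure, and it needs ring closure to outrun hydrogen transfer to C1, which high dilution and slow addition of the stannane favour.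

Step 13
Reactants: 22 bicyclic enone
Product: 24 (4aR,5R,6R,7R)-7-[(tert-butyldimethylsilyl)oxy]-6-[(4-methoxybenzyl)oxy]-4a,5-dimethyl-5,6,7,8-tetrahydronaphthalen-2(4aH)-one, via silyl dienol ether 23 (not isolated)
Conditions: LiN(iPr)2, THF, −78 °C; TMSCl; then Pd(OAc)2, MeCN, rt
Reagents that add atoms: none
Why: Saegusa–Ito oxidation, in which kinetic deprotonation at C9 and β-hydride elimination of the palladium enolate toward C10–H restore C9=C10.

Step 14
Reactants: 24 bicyclic dienone
Product: 25 (3R,4R,4aR,5R,6R,7R)-7-[(tert-butyldimethylsilyl)oxy]-3,4-dihydroxy-6-[(4-methoxybenzyl)oxy]-4a,5-dimethyl-4,4a,5,6,7,8-hexahydronaphthalen-2(3H)-one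
Conditions: OsO4 (5 mol%), N-methylmorpholine N-oxide, citric acid, t-BuOH/H2O, rt
Reagents that add atoms: N-methylmorpholine N-oxide, C[N+]1([O-])CCOCC1; water, O
Why: Upjohn dihydroxylation should take the disubstituted C6=C7 bond in preference to the fully β-substituted C9=C10 bond, from the face opposite the C5 methyl, although the two new centres are lost again in step 15.

Step 15
Reactants: 25 keto diol
Product: 26 (4aS,5R,6R,7R)-7-[(tert-butyldimethylsilyl)oxy]-3-hydroxy-6-[(4-methoxybenzyl)oxy]-4a,5-dimethyl-5,6,7,8-tetrahydronaphthalen-2(4aH)-one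
Conditions: TsOH·H2O (10 mol%), PhH, rt → 40 °C
Reagents that add atoms: none
Why: Acid-catalysed dehydration of the β-hydroxy ketone through the C7/C8 enediol expels the C6 hydroxyl and leaves the diosphenol, whose enol can only lie toward C6 because C9 is already sp2, while the non-basic medium avoids vinylogous loss of the C2 silyloxy group.

Step 16
Reactants: 26 diosphenol
Product: 27 (4aS,5R,6R,7R)-3,7-bis[(tert-butyldimethylsilyl)oxy]-6-[(4-methoxybenzyl)oxy]-4a,5-dimethyl-5,6,7,8-tetrahydronaphthalen-2(4aH)-one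
Conditions: TBSCl, imidazole, DMF, 0 °C → rt
Reagents that add atoms: tert-butyldimethylsilyl chloride, CC(C)(C)[Si](C)(C)Cl
Why: O-silylation of the acidic enol masks the diosphenol before the C3 acylation.

Step 17
Reactants: 27 bis-silyl PMB ether
Product: 28 (4aS,5R,6R,7R)-3,7-bis[(tert-butyldimethylsilyl)oxy]-6-hydroxy-4a,5-dimethyl-5,6,7,8-tetrahydronaphthalen-2(4aH)-one
Conditions: DDQ, CH2Cl2/pH 7 buffer (10:1), 0 °C
Reagents that add atoms: none
Why: Oxidative cleavage of the PMB ether frees only C3–OH, since the silyl ethers and the electron-poor silyloxy dienone are not oxidised by DDQ.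

Step 18
Reactants: 29 (S)-2-methylbutan-1-ol
Product: 30 (S)-2-methylbutanal
Conditions: TEMPO (cat.), KBr, NaOCl, CH2Cl2/H2O (pH 9.5), 0 °C
Reagents that add atoms: none
Why: Anelli oxidation under buffered two-phase conditions gives the α-chiral aldehyde without enolisation, and it is used at once as a solution.

Step 19
Reactants: 30 (S)-2-methylbutanal
Product: 31 ethyl (2E,4E,6S)-6-methylocta-2,4-dienoate
Conditions: triethyl 4-phosphonocrotonate, LiN(SiMe3)2, THF, −78 → 0 °C
Reagents that add atoms: triethyl (E)-4-phosphonocrotonate, CCOC(=O)/C=C/CP(=O)(OCC)OCC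
Why: Vinylogous Horner–Wadsworth–Emmons olefination gives the E,E-dienoate, and the low temperature limits epimerisation of the aldehyde α-centre.

Step 20
Reactants: 31 dienoate ester
Product: 32 (2E,4E,6S)-6-methylocta-2,4-dienoic acid
Conditions: LiOH, THF/MeOH/H2O, rt; then 1 N HCl
Reagents that add atoms: lithium hydroxide, [Li+].[OH-]
Why: Saponification of the ethyl ester, in which the remote C6 centre and the diene geometry are not affected.

Step 21
Reactants: 28 C3 alcohol; 32 dienoic acid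
Product: 34 (1R,2R,3R,8aS)-3,7-bis[(tert-butyldimethylsilyl)oxy]-1,8a-dimethyl-6-oxo-1,2,3,4,6,8a-hexahydronaphthalen-2-yl (2E,4E,6S)-6-methylocta-2,4-dienoate, via mixed anhydride 33 (not isolated)
Conditions: 2,4,6-Cl3C6H2COCl, Et3N, THF, rt; then 28, DMAP, toluene, rt
Reagents that add atoms: none
Why: Yamaguchi esterification, in which the mixed anhydride and DMAP give an acylpyridinium reactive enough for the axial C3 hydroxyl while C2–O and C7–O are silylated.

Step 22
Reactants: 34 bis-silyl ester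
Product: 35 septeremophilane G
Conditions: HF·pyridine, pyridine/THF, 0 °C → rt
Reagents that add atoms: none
Why: Buffered fluoride cleaves the enol silyl ether and the C2 silyl ether in one operation without ester migration, since the C2 and C3 oxygens are trans-diaxial, and without vinylogous elimination at C2.

## Compound list

1 | (E)-but-2-ene | C/C=C/C | starting material
2 | (E)-crotylpotassium | C/C=C/C[K] | intermediate (not isolated)
3 | diisopropyl (E)-but-2-enylboronate | C/C=C/CB(OC(C)C)OC(C)C | intermediate (not isolated)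
4 | diisopropyl (4S,5S)-2-[(E)-but-2-enyl]-1,3,2-dioxaborolane-4,5-dicarboxylate | CC(C)OC(=O)[C@H]1OB(C/C=C/C)O[C@@H]1C(=O)OC(C)C | intermediate
5 | (R)-glyceraldehyde acetonide, (4R)-2,2-dimethyl-1,3-dioxolane-4-carbaldehyde | O=C[C@H]1COC(C)(C)O1 | starting material
6 | tartrate borate ester of alcohol 7 | CC(C)OC(=O)[C@H]1OB(O[C@H]([C@H](C)C=C)[C@H]2COC(C)(C)O2)O[C@@H]1C(=O)OC(C)C | intermediate (not isolated)
7 | (1R,2R)-1-[(4R)-2,2-dimethyl-1,3-dioxolan-4-yl]-2-methylbut-3-en-1-ol | C=C[C@@H](C)[C@@H](O)[C@H]1COC(C)(C)O1 | intermediate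
8 | (4R)-4-{(1R,2R)-1-[(4-methoxybenzyl)oxy]-2-methylbut-3-en-1-yl}-2,2-dimethyl-1,3-dioxolane | C=C[C@@H](C)[C@@H](OCc1ccc(OC)cc1)[C@H]1COC(C)(C)O1 | intermediate
9 | (3S,4R)-4-[(4R)-2,2-dimethyl-1,3-dioxolan-4-yl]-4-[(4-methoxybenzyl)oxy]-3-methylbutan-2-one | CC(=O)[C@@H](C)[C@@H](OCc1ccc(OC)cc1)[C@H]1COC(C)(C)O1 | intermediate
10 | (4R)-4-{(1R,2R)-4-methoxy-1-[(4-methoxybenzyl)oxy]-2,3-dimethylbut-3-en-1-yl}-2,2-dimethyl-1,3-dioxolane (E/Z mixture) | COC=C(C)[C@@H](C)[C@@H](OCc1ccc(OC)cc1)[C@H]1COC(C)(C)O1 | intermediate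
11 | 2-(acetoxymercurio) derivative of aldehyde 12 (Hg on C5) | CC(=O)O[Hg]C(C)(C=O)[C@@H](C)[C@@H](OCc1ccc(OC)cc1)[C@H]1COC(C)(C)O1 | intermediate (not isolated)
12 | (3R,4R)-4-[(4R)-2,2-dimethyl-1,3-dioxolan-4-yl]-4-[(4-methoxybenzyl)oxy]-2,3-dimethylbutanal (both C2 epimers) | O=CC(C)[C@@H](C)[C@@H](OCc1ccc(OC)cc1)[C@H]1COC(C)(C)O1 | intermediate
13 | methyl vinyl ketone | CC(=O)C=C | starting material
14 | 2-{(1R,2R)-1-[(4R)-2,2-dimethyl-1,3-dioxolan-4-yl]-1-[(4-methoxybenzyl)oxy]propan-2-yl}-2-methyl-5-oxohexanal | CC(=O)CCC(C)(C=O)[C@@H](C)[C@@H](OCc1ccc(OC)cc1)[C@H]1COC(C)(C)O1 | intermediate (not isolated)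
15 | 3-hydroxy-4-methyl-4-{(1R,2R)-1-[(4R)-2,2-dimethyl-1,3-dioxolan-4-yl]-1-[(4-methoxybenzyl)oxy]propan-2-yl}cyclohexan-1-one | O=C1CCC(C)([C@@H](C)[C@@H](OCc2ccc(OC)cc2)[C@H]2COC(C)(C)O2)C(O)C1 | intermediate (not isolated)
16 | 4-{(1R,2R)-1-[(4R)-2,2-dimethyl-1,3-dioxolan-4-yl]-1-[(4-methoxybenzyl)oxy]propan-2-yl}-4-methylcyclohex-2-en-1-one (both ring epimers) | O=C1C=CC(C)([C@@H](C)[C@@H](OCc2ccc(OC)cc2)[C@H]2COC(C)(C)O2)CC1 | intermediate
17 | trimethylsilyl dienol ether of 16 (C8–OSiMe3, C8=C9, C6=C7) | C[Si](C)(C)OC1=CCC(C)([C@@H](C)[C@@H](OCc2ccc(OC)cc2)[C@H]2COC(C)(C)O2)C=C1 | intermediate (not isolated)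
18 | 4-{(1R,2R)-1-[(4R)-2,2-dimethyl-1,3-dioxolan-4-yl]-1-[(4-methoxybenzyl)oxy]propan-2-yl}-4-methylcyclohexa-2,5-dien-1-one | O=C1C=CC(C)([C@@H](C)[C@@H](OCc2ccc(OC)cc2)[C@H]2COC(C)(C)O2)C=C1 | intermediate
19 | 4-{(2R,3R,4R)-4,5-dihydroxy-3-[(4-methoxybenzyl)oxy]pentan-2-yl}-4-methylcyclohexa-2,5-dien-1-one | O=C1C=CC(C)([C@@H](C)[C@@H](OCc2ccc(OC)cc2)[C@H](O)CO)C=C1 | intermediate
20 | 4-{(2R,3R,4S)-4-hydroxy-5-iodo-3-[(4-methoxybenzyl)oxy]pentan-2-yl}-4-methylcyclohexa-2,5-dien-1-one | O=C1C=CC(C)([C@@H](C)[C@@H](OCc2ccc(OC)cc2)[C@H](O)CI)C=C1 | intermediate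
21 | 4-{(2R,3R,4S)-4-[(tert-butyldimethylsilyl)oxy]-5-iodo-3-[(4-methoxybenzyl)oxy]pentan-2-yl}-4-methylcyclohexa-2,5-dien-1-one | O=C1C=CC(C)([C@@H](C)[C@@H](OCc2ccc(OC)cc2)[C@H](O[Si](C)(C)C(C)(C)C)CI)C=C1 | intermediate (key-step precursor)
22 | (4aR,5R,6R,7R,8aR)-7-[(tert-butyldimethylsilyl)oxy]-6-[(4-methoxybenzyl)oxy]-4a,5-dimethyl-4a,5,6,7,8,8a-hexahydronaphthalen-2(1H)-one | COc1ccc(CO[C@H]2[C@H](O[Si](C)(C)C(C)(C)C)C[C@@H]3CC(=O)C=C[C@]3(C)[C@H]2C)cc1 | intermediate (key-step product)
23 | trimethylsilyl dienol ether of 22 (C8–OSiMe3, C8=C9, C6=C7) | COc1ccc(CO[C@H]2[C@H](O[Si](C)(C)C(C)(C)C)C[C@@H]3C=C(O[Si](C)(C)C)C=C[C@]3(C)[C@H]2C)cc1 | intermediate (not isolated)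
24 | (4aR,5R,6R,7R)-7-[(tert-butyldimethylsilyl)oxy]-6-[(4-methoxybenzyl)oxy]-4a,5-dimethyl-5,6,7,8-tetrahydronaphthalen-2(4aH)-one | COc1ccc(CO[C@H]2[C@H](O[Si](C)(C)C(C)(C)C)CC3=CC(=O)C=C[C@]3(C)[C@H]2C)cc1 | intermediate
25 | (3R,4R,4aR,5R,6R,7R)-7-[(tert-butyldimethylsilyl)oxy]-3,4-dihydroxy-6-[(4-methoxybenzyl)oxy]-4a,5-dimethyl-4,4a,5,6,7,8-hexahydronaphthalen-2(3H)-one | COc1ccc(CO[C@H]2[C@H](O[Si](C)(C)C(C)(C)C)CC3=CC(=O)[C@H](O)[C@H](O)[C@]3(C)[C@H]2C)cc1 | intermediate
26 | (4aS,5R,6R,7R)-7-[(tert-butyldimethylsilyl)oxy]-3-hydroxy-6-[(4-methoxybenzyl)oxy]-4a,5-dimethyl-5,6,7,8-tetrahydronaphthalen-2(4aH)-one | COc1ccc(CO[C@H]2[C@H](O[Si](C)(C)C(C)(C)C)CC3=CC(=O)C(O)=C[C@]3(C)[C@H]2C)cc1 | intermediate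
27 | (4aS,5R,6R,7R)-3,7-bis[(tert-butyldimethylsilyl)oxy]-6-[(4-methoxybenzyl)oxy]-4a,5-dimethyl-5,6,7,8-tetrahydronaphthalen-2(4aH)-one | COc1ccc(CO[C@H]2[C@H](O[Si](C)(C)C(C)(C)C)CC3=CC(=O)C(O[Si](C)(C)C(C)(C)C)=C[C@]3(C)[C@H]2C)cc1 | intermediate
28 | (4aS,5R,6R,7R)-3,7-bis[(tert-butyldimethylsilyl)oxy]-6-hydroxy-4a,5-dimethyl-5,6,7,8-tetrahydronaphthalen-2(4aH)-one | O[C@H]1[C@H](O[Si](C)(C)C(C)(C)C)CC2=CC(=O)C(O[Si](C)(C)C(C)(C)C)=C[C@]2(C)[C@H]1C | intermediate
29 | (S)-2-methylbutan-1-ol | CC[C@H](C)CO | starting material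
30 | (S)-2-methylbutanal | CC[C@H](C)C=O | intermediate
31 | ethyl (2E,4E,6S)-6-methylocta-2,4-dienoate | CC[C@H](C)/C=C/C=C/C(=O)OCC | intermediate
32 | (2E,4E,6S)-6-methylocta-2,4-dienoic acid | CC[C@H](C)/C=C/C=C/C(=O)O | intermediate
33 | (2E,4E,6S)-6-methylocta-2,4-dienoic 2,4,6-trichlorobenzoic anhydride | CC[C@H](C)/C=C/C=C/C(=O)OC(=O)c1c(Cl)cc(Cl)cc1Cl | intermediate (not isolated)
34 | (1R,2R,3R,8aS)-3,7-bis[(tert-butyldimethylsilyl)oxy]-1,8a-dimethyl-6-oxo-1,2,3,4,6,8a-hexahydronaphthalen-2-yl (2E,4E,6S)-6-methylocta-2,4-dienoate | CC[C@H](C)/C=C/C=C/C(=O)O[C@H]1[C@H](O[Si](C)(C)C(C)(C)C)CC2=CC(=O)C(O[Si](C)(C)C(C)(C)C)=C[C@]2(C)[C@H]1C | intermediate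
35 | septeremophilane G, (1R,2R,3R,8aS)-3,7-dihydroxy-1,8a-dimethyl-6-oxo-1,2,3,4,6,8a-hexahydronaphthalen-2-yl (2E,4E,6S)-6-methylocta-2,4-dienoate | CC[C@H](C)/C=C/C=C/C(=O)O[C@H]1[C@H](O)CC2=CC(=O)C(O)=C[C@]2(C)[C@H]1C | target

## Step count and risks

Total step count: 22 (19 in the main line, 3 for the side-chain acid).
Longest linear sequence: 19 steps (steps 1–17, 21 and 22, from (E)-but-2-ene; 18 from (R)-glyceraldehyde acetonide).

**Step 12 (key step).** The C1 radical may attack the other enone arm through the alternative chair or a boat, giving the C5 epimer, or it may take up hydrogen (from the stannane or from the PMB methylene by 1,5-transfer) before the ring closes. The fallback sets out from iodohydrin 20. DDQ in wet CH2Cl2 removes the PMB group to give iodo diol F1, and 2,2-dimethoxypropane with pyridinium tosylate ties the syn C2/C3 diol into trans-acetonide iodide F2. In the Bu3SnH/AIBN closure of F2 the trans-fused dioxolane can only span two equatorial positions of the forming ring, so only the chair that leads to the C4/C5-cis product remains, and no benzylic hydrogen sits 1,5 to the radical; this should give acetonide enone F3. Aqueous acetic acid then releases diol enone F4, TBSCl and imidazole silylate the less hindered C2 hydroxyl to give C2 silyl ether F5, and 4-methoxybenzyl trichloroacetimidate with catalytic camphorsulfonic acid protects C3, which comes back to the route at 22.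

**Step 21.** Acyl transfer to the axial C3 hydroxyl, which is syn-axial to the C5 methyl, may be slow, leaving the activated dienoic acid time to deconjugate or to scramble its C6 centre. The fallback sets out from alcohol 28. Diethylphosphonoacetic acid and dicyclohexylcarbodiimide, a small acid that acylates hindered alcohols through its ketene, should give phosphonoacetate F7. Aldehyde 30 is extended with (triphenylphosphoranylidene)acetaldehyde to (S,E)-4-methylhex-2-enal F8. A Horner–Wadsworth–Emmons coupling of F7 with F8 under LiCl and DBU then builds the 2E double bond on the ester already in place and comes back to the route at 34.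

**Step 14.** Osmylation of the electron-poor, neopentyl C6=C7 bond may be sluggish, so that attack on C9=C10 or over-oxidation competes. The fallback sets out from dienone 24. Alkaline hydrogen peroxide (H2O2, NaOH, MeOH, 0 °C) should epoxidise only the disubstituted enone to give epoxy enone F6. Brief treatment with aqueous NaOH in dioxane under argon opens the epoxide at C7 and expels the C6 oxygen, which comes back to the route at diosphenol 26 and so replaces steps 14 and 15; the exposure to base is kept short because the C2 silyloxy group can be lost by vinylogous elimination.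

## Further compounds

F1 | step 12 | 4-[(2R,3R,4S)-3,4-dihydroxy-5-iodopentan-2-yl]-4-methylcyclohexa-2,5-dien-1-one (iodo diol) | O=C1C=CC(C)([C@@H](C)[C@@H](O)[C@H](O)CI)C=C1
F2 | step 12 | trans-2,3-acetonide of F1 (trans-acetonide iodide) | O=C1C=CC(C)([C@@H](C)[C@H]2OC(C)(C)O[C@@H]2CI)C=C1
F3 | step 12 | cis-fused bicyclic enone with C2/C3 acetonide (acetonide enone) | CC1(C)O[C@H]2[C@H](O1)C[C@@H]3CC(=O)C=C[C@]3(C)[C@H]2C
F4 | step 12 | cis-fused bicyclic enone with free C2 and C3 hydroxyls (diol enone) | O[C@H]1[C@H](O)C[C@@H]2CC(=O)C=C[C@]2(C)[C@H]1C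
F5 | step 12 | cis-fused bicyclic enone with C2-OTBS and free C3-OH (C2 silyl ether) | O[C@H]1[C@H](O[Si](C)(C)C(C)(C)C)C[C@@H]2CC(=O)C=C[C@]2(C)[C@H]1C
F6 | step 14 | 6,7-epoxide of dienone 24, oxygen anti to the C5 methyl (epoxy enone) | COc1ccc(CO[C@H]2[C@H](O[Si](C)(C)C(C)(C)C)CC3=CC(=O)[C@@H]4O[C@@H]4[C@]3(C)[C@H]2C)cc1
F7 | step 21 | C3 (diethoxyphosphoryl)acetate of alcohol 28 (phosphonoacetate) | CCOP(=O)(OCC)CC(=O)O[C@H]1[C@H](O[Si](C)(C)C(C)(C)C)CC2=CC(=O)C(O[Si](C)(C)C(C)(C)C)=C[C@]2(C)[C@H]1C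
F8 | step 21 | (S,E)-4-methylhex-2-enal | CC[C@H](C)/C=C/C=O
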